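All runs were generated by integration with constants of no real substance; scatter was added.

Wednesday's run ended with 35.2% of the two substrates converted, and you can read from that end what the next flask, with less catalyst, has to work with.

| flask | left-handed substrate | right-handed substrate | partner | protic impurity | catalyst | remark | time |
|---|---|---|---|---|---|---|---|
| Friday's | 0.30 M | 0.30 M | 0.34 M | 0.030 M | 54 mM | run made earlier |  |
| Monday's | 0.30 M | 0.30 M | 0.53 M | 0.030 M | 54 mM | run made earlier |  |
| Wednesday's | 0.30 M | 0.30 M | 0.24 M | 0.030 M | 81 mM | run made earlier |  |
| flask | 0.30 M | 0.30 M | 0.240 M | 0.0300 M | 54 mM |  | 15 d |

- Friday's (time / d: left-handed product / %, right-handed substrate / %): 2.50: 24.6, 35.9; 6.00: 29.8, 31.5; 12.0: 31.4, 30.6; 20.0: 31.7, 30.6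
- Monday's (time / d: left-handed product / %, right-handed substrate / %): 1.25: 25.7, 34.7; 3.00: 35.9, 26.5; 8.00: 43.7, 19.2; 20.0: 45.7, 14.3
- Wednesday's (time / d: left-handed product / %, right-handed substrate / %): 5.00: 21.7, 37.0; 10.0: 22.4, 37.4; 15.0: 22.5, 37.3; 20.0: 22.5, 37.3

(readings scatter by 0.3 percentage points)

* at 15 d, what has stopped the reaction, if anything has (no working catalyst is left / the partner has run out first / forward and back rates have come level / all of the left-handed substrate has reacted / it is still moving)
* how much left-handed product there is at 15 d, in percent of the left-handed substrate and right-handed substrate together charged
* how much right-handed substrate there is at 15 d, in percent of the left-handed substrate and right-handed substrate together charged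
* how much right-handed product there is at 15 d, in percent of the left-handed substrate and right-handed substrate together charged

- catalyst is single-handed; left-handed substrate and right-handed substrate are mirror images of each other, charged as a racemate, each of them at the stated concentration
- the reaction counts as stopped when no species that holds the left-handed substrate and right-handed substrate together changes by six tenths of a point or more over the second half of the time

Take the partner charged less the protic impurity, as a share of both substrates charged: this is the partner ceiling 35.0%, and since that partner is less than the substrates charged, it is the limiting reagent. Wednesday's charge gives 35.0% by the same sum, close to its reading.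

Now the rate, as I reckon it. Friday's run has the flask's catalyst charge, and its free partner (ceiling less conversion read) decayed with a first-order constant, as read, of 0.385 /d between its first two readings. Wednesday's last readings give a selectivity factor of 2.04, so the left-handed substrate reacts about twice as fast as the right-handed substrate. Weighting the left-handed substrate fully and the right-handed by half, Friday's constant scales to a starting constant of 0.729 /d for the flask.

Two things slow it. Thinning substrate is the first: at the ceiling I reckon 0.745 of the right-handed substrate left and the square of that of the left-handed, so the weighted substrate stands at 0.618 of its start, and the constant falls to a closing constant of 0.451 /d. Free partner also falls. Integrating, with the constant linear in conversion, leaves late in the flask a usable partner of 0.618 times exp(−closing constant × time). That is 0.0717% of the usable partner at 15 d. Over the second half the left-handed product, with the larger share, moves about 0.44 percentage points, which is within the stop rule in the notes, so my own reckoning also has the flask stopped at the ceiling.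

The forecast says the partner has run out first, with 22.4% left-handed product, 37.4% right-handed substrate and 12.6% right-handed product: “the same endpoint (35%), only slower”.

The flask's outcome is this: the partner has run out first, with 22.3% left-handed product, 37.4% right-handed substrate and 12.6% right-handed product.

    partner + catalyst + left-handed substrate → catalyst + left-handed product (k = 1.30 /M²/h)
    partner + catalyst + right-handed substrate → catalyst + right-handed product (k = 0.640 /M²/h)
    partner + protic impurity → quenched reagent (k = 7.70 /M/h)
    partner → decomposition product (k = 2.00 × 10⁻⁵ /h)

The flask stands at 34.9% converted against a ceiling of 35.0%, with 0.050% of its charged partner left at 15.0 d. Now take the neighbour with 0.12 M of protic impurity, its other charges held. Its ceiling is 20.0%. That neighbour gives 13.1% left-handed product and 6.92% right-handed product, 20.0% together.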